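(The earlier runs and the new flask are calculated from invented constants, and the scatter is random.)

I decided to judge these flasks by one number instead of a curve, and I left this note for whoever took over the bench.

| flask | substrate | reagent | initiator | remark | time |
|---|---|---|---|---|---|
| west | 43 mM | 2.5 equiv | 5 mol% | run made earlier |  |
| north | 43 mM | 2.4 equiv | 5 mol% | run made earlier |  |
| south | 43 mM | 3.7 equiv | 5 mol% | run made earlier |  |
| birch | 43 mM | 2.00 equiv | 5 mol% |  | 40 min |
| ash | 43 mM | 2.60 equiv | 5 mol% |  | 40 min |
| maple | 43 mM | 3.40 equiv | 5 mol% |  | 40 min |

| run | time / min | substrate / % | product / % |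
|---|---|---|---|
| west | 6.00 | 79 | 13 |
| west | 12.0 | 68 | 20 |
| west | 15.0 | 61 | 22 |
| west | 25.0 | 51 | 31 |
| west | 30.0 | 52 | 31 |
| north | 6.00 | 78 | 12 |
| north | 12.0 | 68 | 20 |
| north | 15.0 | 60 | 22 |
| north | 25.0 | 54 | 27 |
| north | 30.0 | 54 | 30 |
| south | 2.50 | 86 | 9 |
| south | 8.00 | 68 | 22 |
| south | 12.0 | 59 | 29 |
| south | 20.0 | 43 | 39 |
| south | 30.0 | 37 | 45 |

(standard deviation of a reading: 1.5 percentage points)

- what has gone from substrate into another species counts as reacted, even if it can come back

- part of the substrate that has reacted at the end, birch
- part of the substrate that has reacted at the end, ash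
- part of the substrate that has reacted at the end, maple
- what raising the equivalents of reagent from its lowest to its highest value here does to the part of the substrate that has reacted (changes below 5 percentage points count as none) (it falls / it rises / no change)

I called that number the loss per equivalent: minus the natural logarithm of the fraction of substrate left, divided by the equivalents of reagent, a pseudo-first-order exponent with the time course replaced by its mean. South at its last reading gave 0.269 and west gave 0.262. That gap was smaller than the 0.0110 that one reading's scatter moves south, so I treated the number as common to both. West's substrate went from 51% to 52% between 25.0 min and 30.0 min, so I let it stand for 40 min. That gave reacted parts of 41.6% for birch, 50.3% for ash and 59.9% for maple. Expect substrate, product and an unseen remainder, which counts as reacted; in south at its last reading it came to 18.0%. Please add nothing: the number was read at these charges of substrate and initiator.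

The forecast gave 42% (35% to 48%), 51% (46% to 56%) and 61% (55% to 67%), with the trend "it rises", and judged: “This looks like the initiator dying”. Mine stood below it on maple.

The flasks gave 46.0%, 54.9% and 64.6%, and the trend was "it rises", by 19 percentage points.

    initiator → 2 initiating radical (k = 0.0760 min⁻¹)
    2 second chain carrier → ended chains A (k = 3.00 × 10⁷ M⁻¹ s⁻¹)
    2 first chain carrier → ended chains B (k = 6.00 × 10⁸ M⁻¹ s⁻¹)
    substrate + second chain carrier → released group + first chain carrier (k = 4.20 × 10⁵ M⁻¹ min⁻¹)
    first chain carrier → ended carrier (k = 3400 min⁻¹)
    reagent + first chain carrier → product + second chain carrier (k = 2.00 × 10⁵ M⁻¹ min⁻¹)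
    substrate + initiating radical → capped initiator + first chain carrier (k = 86000 M⁻¹ s⁻¹)
    substrate + released group ⇌ idle adduct, settled at all times (K = 20.0 M⁻¹)

Birch's loss per equivalent came out at 0.309 and maple's at 0.306, both above 0.269. The main reason for the gap between birch and maple was the difference in equivalents of reagent: maple's reacted part stood at 64.6%, and with that difference taken away it stood at 46.0%. Maple read at 25 min came earlier than the reading behind 0.269, so that number, giving 40.1% substrate, should run low; the computed flask held 42.5%.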